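**Plan**
- Core numbering: C1 and C4 are the bridgeheads (C1 next to the alkene CH C6, C4 next to C5, which carries the acrylate); C2/C3 are the diketone carbons (C2 on C1); C7 bears CO2H and sits on C4; C8 bears the aryl group and sits on C1.
- Enabling feature: C3 is a ketone carbon and C4 lies β to the C7 carboxyl, so the bridging bond C3–C4 is the central bond of a 1,4-dicarbonyl unit. An acyl anion equivalent at C3 can therefore add to a C7=C4 enoate held in the cyclohexa-1,3-diene ring C1–C6–C5–C4–C7–C8.
- Retrosynthetic cuts, in order: the acid-labile protecting groups; the C2 carbonyl oxygen (C–H oxidation); the C5–alkenyl bond of the side chain (Heck); C3–C4 (Stetter, opens the bicycle); then C7–C8 and C1–C6 with return of CO2 (pyrone Diels–Alder), back to a bromopyrone ester and an (E)-styrene.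
- Forward: the carbocyclic six-membered ring arises first (pyrone cycloaddition, CO2 extrusion) and the bicyclo[2.2.2]octene second (Stetter closure). The danshensu acrylate is then joined at C5, C2 is oxidised and all protecting groups fall in one acid step.
- Stereochemistry: C1/C8 trans from the E-alkene (suprafacial cycloaddition), absolute sense from a chiral Cu(OTf)2–bis(oxazoline) catalyst; C4 from the tether; C7 by equilibration trans to the aryl group; the side-chain centre from (R)-danshensu; the E-acrylate from the Heck reaction.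

Key step: step 8

Assumption: the (S,S)-ligand of step 5 is taken to give the (5S,6R) diene drawn; should the first run show the opposite sense, the (R,R)-ligand is used and nothing else changes.

**Route**

Step 1
Reactants: 1 4-bromobenzene-1,2-diol (4-bromocatechol)
Product: 2 5-bromo-2,2-dimethyl-1,3-benzodioxole
Conditions: 2,2-dimethoxypropane, TsOH·H2O (cat.), toluene, reflux, methanol removed over 4 Å molecular sieves
Reagents that add atoms: 2,2-dimethoxypropane, COC(C)(C)OC
Why: Acid-catalysed ketal exchange (acetonide formation) closes the dioxole ring on the catechol and is driven by removal of methanol; no stereocentre is involved.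

Step 2
Reactants: 3 tert-butyl(but-3-yn-1-yloxy)dimethylsilane
Product: 4 (E)-tert-butyldimethyl{[4-(4,4,5,5-tetramethyl-1,3,2-dioxaborolan-2-yl)but-3-en-1-yl]oxy}silane
Conditions: pinacolborane, Cp2Zr(H)Cl (5 mol%), Et3N (10 mol%), neat, 60 °C
Reagents that add atoms: pinacolborane, [H]B1OC(C)(C)C(C)(C)O1
Why: Zirconium-catalysed hydroboration of a terminal alkyne is a syn, anti-Markovnikov addition and should give the (E)-alkenylboronate only.

Step 3
Reactants: 2 5-bromo-2,2-dimethyl-1,3-benzodioxole; 4 the (E)-alkenylboronate
Product: 5 (E)-tert-butyl{[4-(2,2-dimethyl-1,3-benzodioxol-5-yl)but-3-en-1-yl]oxy}dimethylsilane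
Conditions: Pd(dppf)Cl2 (3 mol%), K2CO3, 1,4-dioxane/H2O, 80 °C
Reagents that add atoms: none
Why: Suzuki–Miyaura coupling of an aryl bromide with an alkenylboronate proceeds with retention of the E geometry, and silyl ether and acetonide tolerate aqueous carbonate.

Step 4
Reactants: 6 methyl 2-oxo-2H-pyran-3-carboxylate
Product: 7 methyl 5-bromo-2-oxo-2H-pyran-3-carboxylate
Conditions: Br2, CH2Cl2, 0 → 23 °C; then Et3N, 0 °C
Reagents that add atoms: bromine, BrBr
Why: Bromination of the 2-pyrone by addition across C5=C6 and amine-induced loss of HBr (the acidic γ-hydrogen at C5 leaves with bromide from C6) places bromine at C5, the only nucleophilic ring position left open by the 3-ester.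

Step 5
Reactants: 5 the (E)-styrene; 7 methyl 5-bromo-2-oxo-2H-pyran-3-carboxylate
Product: 9 methyl (5S,6R)-3-bromo-5-[2-(tert-butyldimethylsilyloxy)ethyl]-6-(2,2-dimethyl-1,3-benzodioxol-5-yl)cyclohexa-1,3-diene-1-carboxylate, via bridged bicyclic lactone 8 (not isolated)
Conditions: Cu(OTf)2 (10 mol%), (S,S)-2,2′-isopropylidenebis(4-tert-butyl-2-oxazoline) (11 mol%), 4 Å molecular sieves, CH2Cl2, −20 → 23 °C; then toluene, 100 °C
Reagents that add atoms: none
Why: Inverse-electron-demand Diels–Alder reaction of a 3-carboalkoxy-2-pyrone with an electron-rich alkene followed by retro-Diels–Alder loss of CO2: the nucleophilic alkene carbon remote from the aryl group bonds to pyrone C6 and the benzylic carbon to C3, the suprafacial addition carries the E geometry into the 5,6-trans relationship, and the copper complex chelated by ester and lactone carbonyls selects the alkene face and so the absolute configuration of both centres.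

Step 6
Reactants: 9 the silyl-protected diene ester
Product: 10 methyl (5S,6R)-3-bromo-6-(2,2-dimethyl-1,3-benzodioxol-5-yl)-5-(2-hydroxyethyl)cyclohexa-1,3-diene-1-carboxylate
Conditions: HF·pyridine, pyridine, THF, 0 → 23 °C
Reagents that add atoms: none
Why: Fluoride-mediated desilylation with buffered HF·pyridine frees the primary alcohol without a base that could shift the diene or epimerise C5.

Step 7
Reactants: 10 the primary alcohol
Product: 11 methyl (5S,6R)-3-bromo-6-(2,2-dimethyl-1,3-benzodioxol-5-yl)-5-(2-oxoethyl)cyclohexa-1,3-diene-1-carboxylate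
Conditions: Dess–Martin periodinane, CH2Cl2, 0 → 23 °C; used at once
Reagents that add atoms: none
Why: Dess–Martin oxidation converts the primary alcohol into the aldehyde under near-neutral conditions that leave the diene ester and both stereocentres untouched.

Step 8
Reactants: 11 the aldehyde (Stetter precursor; ring C5 = core C1, ring C6 = core C8, ring C1 = core C7, ring C2 = core C4)
Product: 13 methyl 5-bromo-8-(2,2-dimethyl-1,3-benzodioxol-5-yl)-3-oxobicyclo[2.2.2]oct-5-ene-7-carboxylate (core numbering; ester on C7 syn to the C2–C3 bridge; aryl on C8 syn to the C5=C6 bridge), via C7-epimeric keto ester 12 (not isolated)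
Conditions: 2-(pentafluorophenyl)-6,7-dihydro-5H-pyrrolo[2,1-c][1,2,4]triazol-2-ium tetrafluoroborate (20 mol%), iPr2NEt (20 mol%), toluene (0.02 M), 23 → 60 °C, argon; then NaOMe (0.2 equiv), MeOH, 23 °C
Reagents that add atoms: none
Why: Proposed new method: the carbene from the triazolium salt adds to the aldehyde, proton transfer gives the hydroxy-enamine (acyl anion equivalent), its nucleophilic C3 adds to C4 (the β-carbon of the C7=C4 ester), the ester enolate is protonated at C7 and release of the carbene leaves the C3 ketone. The closest known reaction is the intramolecular Stetter cyclisation of aliphatic aldehydes onto β-substituted acrylates, and the bridged geometry is that of the ring-closing Michael step in double-Michael routes to bicyclo[2.2.2]octanones; new here is the acyl-anion version of such a bridged closure onto a ring dienoate. The one new ring (C1–C2–C3–C4–C5–C6) closes 6-exo-trig and turns the cyclohexadiene into the bicyclo[2.2.2]oct-5-ene with C5=C6 left in place. C4 is set by the tether, because the arm on C1 (pseudoaxial, trans to the aryl group that is itself pseudoaxial to avoid A(1,2) strain against the ester) reaches C4 only on its own face; C7 is first protonated on that same face by the neighbouring hydroxyl (ester cis to aryl, 12) and is then equilibrated by NaOMe to the isomer with the ester trans to the aryl group. The step needs 1,4-acylation to win over aldol and benzoin pathways and over other electrophilic sites: high dilution and a weak amine base hold back the former, the only other electrophilic diene carbon (C6) could be reached only through a four-membered ring, the alkenyl bromide is inert to the carbene, and the methyl ester is a stronger acceptor than a bulkier ester.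

Step 9
Reactants: 13 the bicyclic keto ester
Product: 14 5-bromo-8-(2,2-dimethyl-1,3-benzodioxol-5-yl)-3-oxobicyclo[2.2.2]oct-5-ene-7-carboxylic acid (core numbering, stereochemistry as in 13)
Conditions: LiOH, THF/MeOH/H2O, 23 °C; then 1 M HCl to pH 3, 0 °C
Reagents that add atoms: lithium hydroxide, [Li+].[OH-]
Why: Saponification of the methyl ester gives the acid without risk to any stereocentre, since C7 is already in its more stable configuration and the bridgehead C4 cannot enolise.

Step 10
Reactants: 15 (R)-danshensu, (2R)-3-(3,4-dihydroxyphenyl)-2-hydroxypropanoic acid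
Product: 17 (2R)-3-(2,2-dimethyl-1,3-benzodioxol-5-yl)-2-hydroxypropanoic acid, via dioxolanone bis-acetonide 16 (not isolated)
Conditions: 2,2-dimethoxypropane, TsOH·H2O (cat.), acetone/toluene, reflux; then LiOH, THF/H2O, 0 °C; 1 M HCl to pH 3
Reagents that add atoms: 2,2-dimethoxypropane, COC(C)(C)OC; lithium hydroxide, [Li+].[OH-]
Why: Acid-catalysed ketalisation protects the catechol while tying the α-hydroxy acid up as a dioxolanone, and cold hydroxide then opens only that activated lactone by acyl–oxygen cleavage, which does not touch the stereocentre.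

Step 11
Reactants: 17 the acetonide hydroxy acid
Product: 18 tert-butyl (2R)-3-(2,2-dimethyl-1,3-benzodioxol-5-yl)-2-hydroxypropanoate
Conditions: tert-butyl 2,2,2-trichloroacetimidate, CH2Cl2/cyclohexane, 23 °C
Reagents that add atoms: tert-butyl 2,2,2-trichloroacetimidate, CC(C)(C)OC(=N)C(Cl)(Cl)Cl
Why: Esterification with the trichloroacetimidate is acid-selective without added catalyst, so the carboxylic acid is tert-butylated while the secondary alcohol stays free.

Step 12
Reactants: 18 the hydroxy ester
Product: 19 tert-butyl (2R)-2-(acryloyloxy)-3-(2,2-dimethyl-1,3-benzodioxol-5-yl)propanoate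
Conditions: acryloyl chloride, Et3N, CH2Cl2, 0 °C
Reagents that add atoms: acryloyl chloride, C=CC(=O)Cl
Why: O-Acylation of the secondary alcohol with an acid chloride and a tertiary amine forms the acrylate ester with retention at the carbinol centre.

Step 13
Reactants: 14 the bromo keto acid; 19 the danshensu acrylate
Product: 20 C7 acid of the bicyclo[2.2.2]oct-5-en-3-one core (stereochemistry as in 13) bearing at C5 the (E)-acrylate of tert-butyl (2R)-3-(2,2-dimethyl-1,3-benzodioxol-5-yl)-2-hydroxypropanoate
Conditions: Pd(OAc)2 (10 mol%), P(o-tol)3 (20 mol%), Et3N (3 equiv), DMF, 80 °C; citric acid work-up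
Reagents that add atoms: none
Why: Mizoroki–Heck reaction of the alkenyl bromide with the acrylate (oxidative addition, syn insertion, syn β-hydride elimination) forms the C5–alkenyl bond as the (E)-alkene, and the bridgehead hydrogen at C4 cannot take part in β-hydride elimination.

Step 14
Reactants: 20 the Heck product
Product: 21 the corresponding bicyclo[2.2.2]oct-5-ene-2,3-dione (yunnaneic acid C with both catechols as acetonides and the side-chain acid as tert-butyl ester)
Conditions: SeO2, 1,4-dioxane/H2O (20:1), 90 °C
Reagents that add atoms: selenium dioxide, O=[Se]=O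
Why: Riley oxidation takes the C2 methylene, the only enolisable position next to the C3 ketone, to a carbonyl group as known for bicyclo[2.2.2]octan-2-ones, and any partial loss of acid-labile groups is harmless one step before their removal.

Step 15
Reactants: 21 the protected diketone
Product: 22 yunnaneic acid C
Conditions: TFA/H2O (9:1), 0 → 23 °C
Reagents that add atoms: none
Why: Acidolysis with aqueous trifluoroacetic acid hydrolyses both catechol acetonides and cleaves the tert-butyl ester in one operation, while the acrylate ester, the diketone and all stereocentres are stable to acid.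

**Compound list**
1 | 4-bromobenzene-1,2-diol (4-bromocatechol) | Oc1ccc(Br)cc1O | starting material
2 | 5-bromo-2,2-dimethyl-1,3-benzodioxole | CC1(C)Oc2ccc(Br)cc2O1 | intermediate
3 | tert-butyl(but-3-yn-1-yloxy)dimethylsilane | C#CCCO[Si](C)(C)C(C)(C)C | starting material
4 | (E)-tert-butyldimethyl{[4-(4,4,5,5-tetramethyl-1,3,2-dioxaborolan-2-yl)but-3-en-1-yl]oxy}silane | CC(C)(C)[Si](C)(C)OCC/C=C/B1OC(C)(C)C(C)(C)O1 | intermediate
5 | (E)-tert-butyl{[4-(2,2-dimethyl-1,3-benzodioxol-5-yl)but-3-en-1-yl]oxy}dimethylsilane | CC(C)(C)[Si](C)(C)OCC/C=C/c1ccc2OC(C)(C)Oc2c1 | intermediate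
6 | methyl 2-oxo-2H-pyran-3-carboxylate | COC(=O)C1=CC=COC1=O | starting material
7 | methyl 5-bromo-2-oxo-2H-pyran-3-carboxylate | COC(=O)C1=CC(Br)=COC1=O | intermediate
8 | methyl 7-bromo-6-[2-(tert-butyldimethylsilyloxy)ethyl]-5-(2,2-dimethyl-1,3-benzodioxol-5-yl)-3-oxo-2-oxabicyclo[2.2.2]oct-7-ene-4-carboxylate (5,6-trans; aryl anti to the lactone bridge drawn; the other bridge diastereomer gives the same diene) | COC(=O)[C@@]12C=C(Br)[C@@H](OC1=O)[C@@H](CCO[Si](C)(C)C(C)(C)C)[C@@H]2c3ccc4OC(C)(C)Oc4c3 | intermediate
9 | methyl (5S,6R)-3-bromo-5-[2-(tert-butyldimethylsilyloxy)ethyl]-6-(2,2-dimethyl-1,3-benzodioxol-5-yl)cyclohexa-1,3-diene-1-carboxylate | COC(=O)C1=CC(Br)=C[C@@H](CCO[Si](C)(C)C(C)(C)C)[C@@H]1c2ccc3OC(C)(C)Oc3c2 | intermediate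
10 | methyl (5S,6R)-3-bromo-6-(2,2-dimethyl-1,3-benzodioxol-5-yl)-5-(2-hydroxyethyl)cyclohexa-1,3-diene-1-carboxylate | COC(=O)C1=CC(Br)=C[C@@H](CCO)[C@@H]1c2ccc3OC(C)(C)Oc3c2 | intermediate
11 | methyl (5S,6R)-3-bromo-6-(2,2-dimethyl-1,3-benzodioxol-5-yl)-5-(2-oxoethyl)cyclohexa-1,3-diene-1-carboxylate | COC(=O)C1=CC(Br)=C[C@@H](CC=O)[C@@H]1c2ccc3OC(C)(C)Oc3c2 | intermediate
12 | C7 epimer of 13 (ester on C7 cis to the aryl group on C8, syn to the C5=C6 bridge) | BrC1=C[C@H]2CC(=O)[C@@H]1[C@@H](C(=O)OC)[C@H]2c3ccc4OC(C)(C)Oc4c3 | intermediate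
13 | methyl 5-bromo-8-(2,2-dimethyl-1,3-benzodioxol-5-yl)-3-oxobicyclo[2.2.2]oct-5-ene-7-carboxylate (core numbering; 7,8-trans; ester syn to the C2–C3 bridge, aryl syn to the C5=C6 bridge) | BrC1=C[C@H]2CC(=O)[C@@H]1[C@H](C(=O)OC)[C@H]2c3ccc4OC(C)(C)Oc4c3 | intermediate
14 | 5-bromo-8-(2,2-dimethyl-1,3-benzodioxol-5-yl)-3-oxobicyclo[2.2.2]oct-5-ene-7-carboxylic acid (core numbering, stereochemistry as in 13) | BrC1=C[C@H]2CC(=O)[C@@H]1[C@H](C(=O)O)[C@H]2c3ccc4OC(C)(C)Oc4c3 | intermediate
15 | (R)-danshensu, (2R)-3-(3,4-dihydroxyphenyl)-2-hydroxypropanoic acid | O[C@H](Cc1ccc(O)c(O)c1)C(=O)O | starting material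
16 | (5R)-5-[(2,2-dimethyl-1,3-benzodioxol-5-yl)methyl]-2,2-dimethyl-1,3-dioxolan-4-one | CC1(C)O[C@H](Cc2ccc3OC(C)(C)Oc3c2)C(=O)O1 | intermediate
17 | (2R)-3-(2,2-dimethyl-1,3-benzodioxol-5-yl)-2-hydroxypropanoic acid | O[C@H](Cc1ccc2OC(C)(C)Oc2c1)C(=O)O | intermediate
18 | tert-butyl (2R)-3-(2,2-dimethyl-1,3-benzodioxol-5-yl)-2-hydroxypropanoate | O[C@H](Cc1ccc2OC(C)(C)Oc2c1)C(=O)OC(C)(C)C | intermediate
19 | tert-butyl (2R)-2-(acryloyloxy)-3-(2,2-dimethyl-1,3-benzodioxol-5-yl)propanoate | C=CC(=O)O[C@H](Cc1ccc2OC(C)(C)Oc2c1)C(=O)OC(C)(C)C | intermediate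
20 | Heck product: acid 14 with bromine replaced by the (E)-acrylate side chain of 19 (C2 methylene, C3 ketone) | O=C(/C=C/C1=C[C@H]2CC(=O)[C@@H]1[C@H](C(=O)O)[C@H]2c3ccc4OC(C)(C)Oc4c3)O[C@H](Cc5ccc6OC(C)(C)Oc6c5)C(=O)OC(C)(C)C | intermediate
21 | 2,3-dione of 20 (protected yunnaneic acid C) | O=C(/C=C/C1=C[C@H]2C(=O)C(=O)[C@@H]1[C@H](C(=O)O)[C@H]2c3ccc4OC(C)(C)Oc4c3)O[C@H](Cc5ccc6OC(C)(C)Oc6c5)C(=O)OC(C)(C)C | intermediate
22 | yunnaneic acid C | O=C(/C=C/C1=C[C@H]2C(=O)C(=O)[C@@H]1[C@H](C(=O)O)[C@H]2c1ccc(O)c(O)c1)O[C@H](Cc1ccc(O)c(O)c1)C(=O)O | target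

**Totals**
Total step count: 15.
Longest linear sequence: 10 steps (1, 3, 5, 6, 7, 8, 9, 13, 14, 15, from 4-bromocatechol).

**Steps most likely to fail**

Step 8 (Stetter closure). The acyl anion equivalent may not reach C4 fast enough, so that aldehyde self-condensation, or base-induced migration of the diene followed by aromatisation, takes over. The fallback uses known ketyl–olefin chemistry and sets out from 11. SmI2 with tert-butanol in THF at −78 °C (no HMPA, so that the alkenyl bromide is spared) should add the ketyl carbon C3 to C4 of the enoate. This would give the C3 carbinol methyl 5-bromo-8-(2,2-dimethyl-1,3-benzodioxol-5-yl)-3-hydroxybicyclo[2.2.2]oct-5-ene-7-carboxylate F1. Dess–Martin oxidation of the carbinol and the NaOMe equilibration already used in step 8 bring the material back to the route at 13.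

Step 5 (asymmetric pyrone cycloaddition). Facial discrimination by the catalyst may be insufficient, or the Lewis acid may oligomerise the electron-rich styrene before cycloaddition. The fallback sets out from 5 and 7 and gives up asymmetric induction for a separation. The cycloaddition is run with the achiral Zn(OTf)2, or simply in toluene at 100 °C. It then passes through the racemic lactone, whose unwanted half is the mirror-image lactone F2, and gives the diene as a racemate. Preparative chromatography on a cellulose tris(3,5-dimethylphenylcarbamate) phase separates the enantiomers. The (5R,6S) diene F3 is set aside and the (5S,6R) enantiomer rejoins the route at 9.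

Step 14 (Riley oxidation). SeO2 may over-oxidise or attack benzylic C–H bonds, and protecting groups may be lost early in the hot acidic medium, which would complicate isolation. The fallback sets out from 20 and replaces the one-step oxidation by a two-stage sequence under mild conditions. Soft enolisation with TMSOTf and Et3N should give the C2=C3 trimethylsilyl enol ether, with the acid silylated as well, the bis(trimethylsilyl) derivative F4. Rubottom oxidation with dimethyldioxirane and a mild acidic work-up should give the C2 hydroxy ketone F5. Dess–Martin oxidation then returns the route at 21.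

Further compounds
F1 | step 8 | methyl 5-bromo-8-(2,2-dimethyl-1,3-benzodioxol-5-yl)-3-hydroxybicyclo[2.2.2]oct-5-ene-7-carboxylate (core numbering; configurations at C3 and C7 open) | BrC1=C[C@H]2CC(O)[C@@H]1C(C(=O)OC)[C@H]2c3ccc4OC(C)(C)Oc4c3
F2 | step 5 | mirror image of lactone 8 | COC(=O)[C@]12C=C(Br)[C@H](OC1=O)[C@H](CCO[Si](C)(C)C(C)(C)C)[C@H]2c3ccc4OC(C)(C)Oc4c3
F3 | step 5 | methyl (5R,6S)-3-bromo-5-[2-(tert-butyldimethylsilyloxy)ethyl]-6-(2,2-dimethyl-1,3-benzodioxol-5-yl)cyclohexa-1,3-diene-1-carboxylate | COC(=O)C1=CC(Br)=C[C@H](CCO[Si](C)(C)C(C)(C)C)[C@H]1c2ccc3OC(C)(C)Oc3c2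
F4 | step 14 | bis(trimethylsilyl) derivative of 20 (C2=C3 silyl enol ether and C7 silyl ester) | O=C(/C=C/C1=C[C@H]2C=C(O[Si](C)(C)C)[C@@H]1[C@H](C(=O)O[Si](C)(C)C)[C@H]2c3ccc4OC(C)(C)Oc4c3)O[C@H](Cc5ccc6OC(C)(C)Oc6c5)C(=O)OC(C)(C)C
F5 | step 14 | C2 hydroxy ketone of 20 (configuration at C2 open) | O=C(/C=C/C1=C[C@H]2C(O)C(=O)[C@@H]1[C@H](C(=O)O)[C@H]2c3ccc4OC(C)(C)Oc4c3)O[C@H](Cc5ccc6OC(C)(C)Oc6c5)C(=O)OC(C)(C)C
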